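## Retrosynthetic overview

Numbering: ring A is C1 (OMe), C2 (Br), C3 (Me), C4 (Cl), C5 (OH), C6 (acyl); the ketone carbon is C7; ring B is C1' (on C7), C2' (CHO), C3' (OH), C4' (H), C5' (OH), C6' (prenyl).
The plan rests on ring A, a benzene with six different substituents arranged almost mirror-symmetrically about the C3–C6 axis, so that OH versus OMe must be matched to Cl versus Br; its C5(OH)–C6(carbon)–C1(OMe) triad is what a vinylketene/ynol ether benzannulation produces.
Ring A is made last, by disconnecting C5–C6 and C1–C2 (C4–C5 being the electrocyclic closure) into 2-bromo-4-chloro-3-methylcyclobutenone 7 and the ring B methoxyalkyne 20, so both halogens arrive with the four-carbon piece; after it come phenol protection, desilylation, double oxidation (C7 and the C2' carbon) and MOM removal.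
Alkyne 20 comes from lithium methoxyacetylide and the lactol of a 7-prenyl-4,6-bis(MOM-oxy)phthalide (ring B bought as 3,5-dimethoxybenzoic acid; the lactone ring is temporary); 7 comes from propyne and dichloroketene by C2 bromination and one dechlorination.

Key step: step 12

Remark: the C7 carbinol, C4 of the cyclobutenone and the lactol carbon are racemic and are all destroyed before the achiral target, so no stereocontrol is needed.

## Route

Step 1
Reactants: 1 propyne; 2 trichloroacetyl chloride
Product: 4 4,4-dichloro-3-methylcyclobut-2-en-1-one, via dichloroketene 3 (not isolated)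
Conditions: Zn–Cu couple, POCl3, Et2O, 0 °C to rt (2 added slowly to excess propyne)
Reagents that add atoms: none
Why: Zinc dehalogenation of 2 gives dichloroketene, and its [2+2] cycloaddition with a terminal alkyne joins the terminal alkyne carbon to the ketene carbonyl carbon, so the methyl group ends at C3 next to CCl2 (ketene–alkyne cycloaddition).

Step 2
Reactants: 4 4,4-dichloro-3-methylcyclobut-2-en-1-one
Product: 6 2-bromo-4,4-dichloro-3-methylcyclobut-2-en-1-one, via 2,3-dibromo-4,4-dichloro-3-methylcyclobutanone 5 (not isolated)
Conditions: Br2, CH2Cl2, 0 °C to rt; then Et3N, −20 °C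
Reagents that add atoms: bromine, BrBr
Why: Bromine addition to the enone followed by amine dehydrobromination (bromination–dehydrobromination of an enone) can only eliminate through the single acidic hydrogen at C2, because C4 carries no hydrogen at this stage, so bromine is fixed at C2.

Step 3
Reactants: 6 2-bromo-4,4-dichloro-3-methylcyclobut-2-en-1-one
Product: 7 2-bromo-4-chloro-3-methylcyclobut-2-en-1-one (racemic)
Conditions: Zn dust (1.1 equiv), AcOH, TMEDA, EtOH, 0 °C
Reagents that add atoms: none
Why: Zinc reduction of an α,α-dichloro ketone should stop after one chlorine with limiting metal in the cold, since the first C–Cl bond of the gem-dichloride is reduced more easily than the second or the vinylic C–Br bond, and the diamine ties up zinc salts that would promote allylic halide migration; C4 is formed racemic.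

Step 4
Reactants: 8 3,5-dimethoxybenzoic acid
Product: 10 4,6-dimethoxyisobenzofuran-1(3H)-one, via 2-(hydroxymethyl)-3,5-dimethoxybenzoic acid 9 (not isolated)
Conditions: aq. HCHO, conc. HCl, AcOH, 90 °C
Reagents that add atoms: formaldehyde, C=O
Why: Acid-mediated hydroxymethylation (Blanc-type electrophilic substitution) should occur ortho to one methoxy group and para to the other, next to the carboxyl group, and the benzylic alcohol then lactonises to the phthalide.

Step 5
Reactants: 10 4,6-dimethoxyisobenzofuran-1(3H)-one
Product: 11 7-bromo-4,6-dimethoxyisobenzofuran-1(3H)-one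
Conditions: NBS, MeCN, rt
Reagents that add atoms: N-bromosuccinimide, O=C1CCC(=O)N1Br
Why: Electrophilic aromatic bromination should go to C7, ortho to one methoxy group and para to the other, in preference to the crowded C5 between the two methoxy groups, as is usual for 3,5-dimethoxybenzoates.

Step 6
Reactants: 11 7-bromo-4,6-dimethoxyisobenzofuran-1(3H)-one
Product: 12 7-bromo-4,6-dihydroxyisobenzofuran-1(3H)-one
Conditions: BBr3, CH2Cl2, −78 °C to rt; aq. work-up
Reagents that add atoms: none
Why: BBr3 cleaves both aryl methyl ethers by Lewis acid complexation and bromide attack on methyl (ether demethylation), while the lactone and the aryl bromide should be retained.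

Step 7
Reactants: 12 7-bromo-4,6-dihydroxyisobenzofuran-1(3H)-one
Product: 13 7-bromo-4,6-bis(methoxymethoxy)isobenzofuran-1(3H)-one
Conditions: MOMCl, iPr2NEt, CH2Cl2, 0 °C to rt
Reagents that add atoms: chloromethyl methyl ether (MOMCl), COCCl
Why: O-Alkylation of both phenols with MOMCl under amine base installs acetals that can later be removed by mild acid without touching the ring A methyl ether.

Step 8
Reactants: 13 7-bromo-4,6-bis(methoxymethoxy)isobenzofuran-1(3H)-one
Product: 14 4,6-bis(methoxymethoxy)-7-(3-methylbut-2-en-1-yl)isobenzofuran-1(3H)-one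
Conditions: prenylB(pin), PdCl2(IPent)(3-chloropyridine) (cat.; IPent = 1,3-bis(2,6-di(pentan-3-yl)phenyl)imidazol-2-ylidene), K3PO4, THF/H2O, 65 °C; work-up at pH 4
Reagents that add atoms: prenylboronic acid pinacol ester, CC(C)=CCB1OC(C)(C)C(C)(C)O1
Why: Suzuki–Miyaura coupling with a bulky N-heterocyclic carbene ligand on palladium should make reductive elimination occur from the primary allyl terminus, giving the linear prenyl arene and not the reverse-prenyl isomer, and such catalysts tolerate doubly ortho-substituted bromides.

Step 9
Reactants: 14 4,6-bis(methoxymethoxy)-7-(3-methylbut-2-en-1-yl)isobenzofuran-1(3H)-one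
Product: 15 4,6-bis(methoxymethoxy)-7-(3-methylbut-2-en-1-yl)-1,3-dihydroisobenzofuran-1-ol (racemic)
Conditions: DIBAL-H (1.1 equiv), CH2Cl2, −78 °C; aq. potassium sodium tartrate
Reagents that add atoms: none
Why: Low-temperature DIBAL-H reduction of a lactone stops at the aluminium hemiacetal stage and gives the lactol on work-up (partial lactone reduction); the lactol carbon is racemic.

Step 10
Reactants: 15 the lactol; 16 chloroacetaldehyde dimethyl acetal
Product: 19 1-[2-(hydroxymethyl)-3,5-bis(methoxymethoxy)-6-(3-methylbut-2-en-1-yl)phenyl]-3-methoxyprop-2-yn-1-ol (racemic), via lithium methoxyacetylide 17 (not isolated), via ring-opened hydroxy aldehyde 18 (not isolated)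
Conditions: 16, LiNEt2 (3 equiv per 16), THF, 0 °C; then 15 (0.25 equiv), −78 to 0 °C; aq. NaHCO3
Reagents that add atoms: none
Why: Double elimination (HCl, MeOH) from the chloroacetal and deprotonation give the methoxyacetylide, and the deprotonated lactol reacts through its open aldehyde form by 1,2-addition of the acetylide; the C7 carbinol is formed racemic and is oxidised later.

Step 11
Reactants: 19 the diol
Product: 20 bis-TBS ether of 19 (racemic)
Conditions: TBSCl, imidazole, DMAP (cat.), DMF, rt to 35 °C (crude 19 used at once)
Reagents that add atoms: tert-butyldimethylsilyl chloride (TBSCl), CC(C)(C)[Si](C)(C)Cl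
Why: Silylation of both hydroxyls under basic conditions protects them from the ketenes of the next step and keeps the acid-sensitive 3-methoxypropargylic alcohol away from Meyer–Schuster rearrangement.

Step 12
Reactants: 7 2-bromo-4-chloro-3-methylcyclobut-2-en-1-one (1.5 equiv); 20 the ring B methoxyalkyne
Product: 25 ring A phenol on the silylated C7 carbinol (racemic), via bromo(chlorovinyl)ketene 21 (not isolated), via 4-bromo-4-vinylcyclobutenone adduct 22 (not isolated), via dienylketene 23 (not isolated), via 6-chlorocyclohexa-2,4-dienone 24 (not isolated)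
Conditions: toluene, 80 °C then 110 °C, Ar, base-washed glass, no additive
Reagents that add atoms: none
Why: Proposed new method: heating should open 7 by conrotatory 4π ring opening (chlorine turning outward) to ketene 21, whose carbonyl carbon is attacked by the alkyne carbon β to the methoxy group in a [2+2] cycloaddition giving 22; 4π opening of 22 (bromine outward, vinyl inward) gives dienylketene 23, 6π electrocyclisation gives dienone 24, and tautomerisation gives phenol 25. The closest known reaction is the Danheiser benzannulation of 3-alkylcyclobutenones with alkoxy- or siloxyalkynes to resorcinol monoethers; a 2,4-dihalocyclobutenone and an alkyne this hindered have not been tried. Ring A is closed by a thermal disrotatory 6π electrocyclisation forming C4–C5, after C5–C6 and C1–C2 were made in the [2+2] step. No new stereocentre remains, because C4 of 7 and the sp3 centres of 22 and 24 become trigonal, and the racemic C7 carbinol is only carried along. The selectivity needed is the orientation of the ketene–alkyne addition, and the polarisation of the ynol ether secures it (the carbon β to oxygen is the nucleophile), placing OMe beside Br and OH beside Cl; the haloketene is also more electrophilic than an alkylketene and a methyl ynol ether cannot lose an alkene by retro-ene reaction. Neutral, halide-free heating should suppress allylic halide migration in 7, which would exchange the chlorine and bromine positions.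

Step 13
Reactants: 25 ring A phenol
Product: 26 ring A MOM ether of 25 (racemic)
Conditions: MOMCl, iPr2NEt, CH2Cl2, 0 °C to reflux
Reagents that add atoms: chloromethyl methyl ether (MOMCl), COCCl
Why: O-Alkylation of the phenol, acidified by the ortho chlorine, masks it before the oxidation (phenol protection), and silyl migration from the carbinol to the phenol is uphill because it would trade a phenoxide for an alkoxide.

Step 14
Reactants: 26 the tris-MOM bis-silyl ether
Product: 27 tris-MOM diol (racemic)
Conditions: Bu4NF, THF, 0 °C to rt
Reagents that add atoms: none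
Why: Fluoride cleaves both Si–O bonds (desilylation driven by the Si–F bond) under basic conditions that should leave the MOM acetals and the ionisable diaryl carbinol untouched.

Step 15
Reactants: 27 the diol
Product: 28 tris-MOM keto aldehyde
Conditions: (COCl)2, DMSO, CH2Cl2, −78 to −45 °C; then Et3N, −78 °C to rt
Reagents that add atoms: none
Why: In the Swern oxidation both hydroxyls are activated in the cold before the amine is added, so ketone and aldehyde appear together and the hydroxy aldehyde cannot close to a lactol and be over-oxidised to a phthalide.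

Step 16
Reactants: 28 the tris-MOM keto aldehyde
Product: 29 Pestalone H
Conditions: 3 M aq. HCl, MeOH/THF, 40 °C
Reagents that add atoms: none
Why: Acid-catalysed acetal cleavage (MOM removal) frees the three phenols, two of them helped by hydrogen bonding to a neighbouring carbonyl, under conditions mild enough that the prenyl group should not cyclise onto the C5' phenol and the aryl methyl ether stays.

## Compound list

1 | propyne | CC#C | starting material
2 | trichloroacetyl chloride | O=C(Cl)C(Cl)(Cl)Cl | starting material
3 | dichloroketene | O=C=C(Cl)Cl | intermediate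
4 | 4,4-dichloro-3-methylcyclobut-2-en-1-one | O=C1C=C(C)C1(Cl)Cl | intermediate
5 | 2,3-dibromo-4,4-dichloro-3-methylcyclobutanone (racemic) | O=C1C(Br)C(C)(Br)C1(Cl)Cl | intermediate
6 | 2-bromo-4,4-dichloro-3-methylcyclobut-2-en-1-one | O=C1C(Br)=C(C)C1(Cl)Cl | intermediate
7 | 2-bromo-4-chloro-3-methylcyclobut-2-en-1-one (racemic) | O=C1C(Br)=C(C)C1Cl | intermediate
8 | 3,5-dimethoxybenzoic acid | COc1cc(OC)cc(c1)C(=O)O | starting material
9 | 2-(hydroxymethyl)-3,5-dimethoxybenzoic acid | COc1cc(OC)c(CO)c(c1)C(=O)O | intermediate
10 | 4,6-dimethoxyisobenzofuran-1(3H)-one | COc1cc(OC)c2COC(=O)c2c1 | intermediate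
11 | 7-bromo-4,6-dimethoxyisobenzofuran-1(3H)-one | COc1cc(OC)c2COC(=O)c2c1Br | intermediate
12 | 7-bromo-4,6-dihydroxyisobenzofuran-1(3H)-one | Oc1cc(O)c2COC(=O)c2c1Br | intermediate
13 | 7-bromo-4,6-bis(methoxymethoxy)isobenzofuran-1(3H)-one | COCOc1cc(OCOC)c2COC(=O)c2c1Br | intermediate
14 | 4,6-bis(methoxymethoxy)-7-(3-methylbut-2-en-1-yl)isobenzofuran-1(3H)-one | COCOc1cc(OCOC)c2COC(=O)c2c1CC=C(C)C | intermediate
15 | 4,6-bis(methoxymethoxy)-7-(3-methylbut-2-en-1-yl)-1,3-dihydroisobenzofuran-1-ol (racemic) | COCOc1cc(OCOC)c2COC(O)c2c1CC=C(C)C | intermediate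
16 | chloroacetaldehyde dimethyl acetal | COC(CCl)OC | starting material
17 | lithium methoxyacetylide | [Li]C#COC | intermediate
18 | 2-(hydroxymethyl)-3,5-bis(methoxymethoxy)-6-(3-methylbut-2-en-1-yl)benzaldehyde (open form of 15, present as its lithium alkoxide) | COCOc1cc(OCOC)c(CO)c(C=O)c1CC=C(C)C | intermediate
19 | 1-[2-(hydroxymethyl)-3,5-bis(methoxymethoxy)-6-(3-methylbut-2-en-1-yl)phenyl]-3-methoxyprop-2-yn-1-ol (racemic) | COC#CC(O)c1c(CO)c(OCOC)cc(OCOC)c1CC=C(C)C | intermediate
20 | bis-TBS ether of 19, the ring B methoxyalkyne (racemic) | COC#CC(O[Si](C)(C)C(C)(C)C)c1c(CO[Si](C)(C)C(C)(C)C)c(OCOC)cc(OCOC)c1CC=C(C)C | intermediate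
21 | (E)-2-bromo-4-chloro-3-methylbuta-1,3-dien-1-one, the bromo(chlorovinyl)ketene | O=C=C(Br)/C(C)=C/Cl | intermediate
22 | 4-bromo-4-[(E)-1-chloroprop-1-en-2-yl]-3-methoxycyclobut-2-en-1-one carrying the ring B silyloxymethine at C2 (mixture of racemic diastereomers) | COC1=C(C(O[Si](C)(C)C(C)(C)C)c2c(CO[Si](C)(C)C(C)(C)C)c(OCOC)cc(OCOC)c2CC=C(C)C)C(=O)C1(Br)/C(C)=C/Cl | intermediate
23 | dienylketene from ring opening of 22, bromine outward (racemic) | O=C=C(C(O[Si](C)(C)C(C)(C)C)c1c(CO[Si](C)(C)C(C)(C)C)c(OCOC)cc(OCOC)c1CC=C(C)C)/C(OC)=C(Br)\C(C)=C\Cl | intermediate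
24 | 4-bromo-6-chloro-3-methoxy-5-methylcyclohexa-2,4-dien-1-one carrying the ring B silyloxymethine at C2 (mixture of racemic diastereomers) | COC1=C(C(O[Si](C)(C)C(C)(C)C)c2c(CO[Si](C)(C)C(C)(C)C)c(OCOC)cc(OCOC)c2CC=C(C)C)C(=O)C(Cl)C(C)=C1Br | intermediate
25 | 4-bromo-6-chloro-3-methoxy-5-methyl-2-[(TBSO)(aryl)methyl]phenol, aryl = 2-(TBSO-methyl)-3,5-bis(methoxymethoxy)-6-(3-methylbut-2-en-1-yl)phenyl (racemic) | COc1c(Br)c(C)c(Cl)c(O)c1C(O[Si](C)(C)C(C)(C)C)c1c(CO[Si](C)(C)C(C)(C)C)c(OCOC)cc(OCOC)c1CC=C(C)C | intermediate
26 | ring A MOM ether of 25 (racemic) | COc1c(Br)c(C)c(Cl)c(OCOC)c1C(O[Si](C)(C)C(C)(C)C)c1c(CO[Si](C)(C)C(C)(C)C)c(OCOC)cc(OCOC)c1CC=C(C)C | intermediate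
27 | tris-MOM diol: C7 carbinol and C2' hydroxymethyl free (racemic) | COc1c(Br)c(C)c(Cl)c(OCOC)c1C(O)c1c(CO)c(OCOC)cc(OCOC)c1CC=C(C)C | intermediate
28 | tris-MOM ether of Pestalone H | COc1c(Br)c(C)c(Cl)c(OCOC)c1C(=O)c1c(C=O)c(OCOC)cc(OCOC)c1CC=C(C)C | intermediate
29 | Pestalone H | COc1c(Br)c(C)c(Cl)c(O)c1C(=O)c1c(C=O)c(O)cc(O)c1CC=C(C)C | target

## Step count and risks

Total steps: 16. Longest linear sequence: 13 steps (steps 4 to 16, from 3,5-dimethoxybenzoic acid 8); the cyclobutenone arm is 3 steps (steps 1 to 3).

**1. Step 12 (key benzannulation).** The dihalocyclobutenone may decompose or exchange its halogens before ring opening. The bromoketene may dimerise or add to the prenyl alkene faster than it captures the hindered alkyne. The product phenol may also lose silanol to an ortho-quinone methide at 110 °C.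

Fallback with known chemistry, setting out from 4 and 20 and coming back at 25. Exhaustive dechlorination of 4 (excess Zn, AcOH, TMEDA, EtOH, rt) gives 3-methylcyclobut-2-en-1-one F1. Heating F1 with 20 (toluene, 80 then 110 °C) is the established alkylcyclobutenone/alkoxyalkyne case and should give the halogen-free ring A phenol F2 (C2–H, C4–H). NBS (1 equiv, MeCN, −40 °C) should brominate para to the free phenol to give the C2-bromophenol F3. NCS (DMF, rt) then fills C4, the last free ring A position, to give 25. The price is electrophilic halogenation beside the prenyl group and a para/ortho choice in the first halogenation.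

**2. Step 3 (single dechlorination).** The reduction may run on to the chlorine-free enone, may remove the vinylic bromine, or zinc salts may trigger allylic halide migration that exchanges Cl and Br. The bromine addition of step 2 to so electron-poor an alkene is a related weakness.

Fallback setting out from 4 and 20 and coming back at 25; it by-passes steps 2 and 3. Compound 4, which has no vinyl bromide, is reduced with one equivalent of zinc under the same conditions to 4-chloro-3-methylcyclobut-2-en-1-one F4. Heating F4 with 20 should give the C4-chlorinated ring A phenol F5; the chlorine still arrives with the four-carbon piece, so it stays correlated with the phenol. NBS (MeCN, −40 °C) then brominates C2, the only free ring A position and para to the hydroxyl, to give 25.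

**3. Step 8 (prenyl coupling).** Transmetallation through the tertiary allyl terminus may give the reverse-prenyl isomer. Oxidative addition at the doubly ortho-substituted bromide may be slow. The aqueous base may open the lactone.

Fallback setting out from 13 and coming back at 14. Coupling of 13 with allylB(pin) under the same palladium catalysis gives the 7-allyl phthalide F6, where no α/γ question arises. Cross-metathesis of F6 with excess 2-methylbut-2-ene (second-generation Grubbs catalyst, CH2Cl2, 40 °C) converts the allyl group into the prenyl group of 14.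

## Further compounds

F1 | step 12 | 3-methylcyclobut-2-en-1-one | O=C1C=C(C)C1
F2 | step 12 | halogen-free ring A phenol: 3-methoxy-5-methyl-2-[(TBSO)(aryl)methyl]phenol (racemic) | COc1cc(C)cc(O)c1C(O[Si](C)(C)C(C)(C)C)c1c(CO[Si](C)(C)C(C)(C)C)c(OCOC)cc(OCOC)c1CC=C(C)C
F3 | step 12 | C2-bromophenol: 4-bromo-3-methoxy-5-methyl-2-[(TBSO)(aryl)methyl]phenol (racemic) | COc1c(Br)c(C)cc(O)c1C(O[Si](C)(C)C(C)(C)C)c1c(CO[Si](C)(C)C(C)(C)C)c(OCOC)cc(OCOC)c1CC=C(C)C
F4 | step 3 | 4-chloro-3-methylcyclobut-2-en-1-one (racemic) | O=C1C=C(C)C1Cl
F5 | step 3 | C4-chlorophenol: 6-chloro-3-methoxy-5-methyl-2-[(TBSO)(aryl)methyl]phenol (racemic) | COc1cc(C)c(Cl)c(O)c1C(O[Si](C)(C)C(C)(C)C)c1c(CO[Si](C)(C)C(C)(C)C)c(OCOC)cc(OCOC)c1CC=C(C)C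
F6 | step 8 | 7-allyl-4,6-bis(methoxymethoxy)isobenzofuran-1(3H)-one | COCOc1cc(OCOC)c2COC(=O)c2c1CC=C
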